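**Retrosynthetic overview**
1. The oxolane O–C10 bond is closed last, on the complete C24 skeleton, by a cobalt-catalysed aerobic oxidative cyclisation with hydrogen-atom termination of alkenol 22 (sets C10, 2,5-trans); only ester hydrolysis follows.
2. Enabling feature: the C7 hydroxyl, on the carbon exocyclic to dioxane C6, lies four atoms from C10 of the C10=C11 alkene (array O–C7–C8–C9–C10=C11), so the cobalt-bound oxygen reaches only this one of four C=C units and the C7 substituent steers C10.
3. C10=C11 is made by Wittig union of core aldehyde 19 with the C11–C24 (Z,Z)-dienyl ylide (Cadiot–Chodkiewicz coupling, Boland reduction).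
4. The core uses the hidden twofold rotational symmetry of C3–C10: (S,S)-epoxide 14 of a symmetric trienedioate is perhydrolysed (no regiochemical issue) to C6–OOH/C7–OH, a 6-exo peroxy-Michael addition closes the 1,2-dioxane (C3), and the untouched distal enoate is a masked C10 aldehyde.
5. Ring order: 1,2-dioxane (step 11), then oxolane (step 16).

Key step: step 16

Remark: atoms are numbered C1 (carboxyl carbon) to C24 (terminal alkene carbon) of the target throughout; the L-series Shi ketone used in step 9 is assumed to be accessible from L-sorbose and is treated as a reagent.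

**Step 1**
Reactants: 1 oct-7-yn-1-ol
Product: 2 8-bromooct-7-yn-1-ol
Conditions: NBS, AgNO3 (10 mol%), acetone, rt
Reagents that add atoms: N-bromosuccinimide, O=C1CCC(=O)N1Br
Why: Silver-catalysed electrophilic bromination of the terminal alkyne C–H gives the 1-bromoalkyne needed as electrophilic coupling partner, and the free hydroxyl is inert.

**Step 2**
Reactants: 2 8-bromooct-7-yn-1-ol; 3 hex-1-en-5-yne
Product: 4 tetradec-13-ene-7,9-diyn-1-ol
Conditions: CuCl (5 mol%), NH2OH·HCl, n-BuNH2 (30% aq.), Et2O, 0 °C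
Reagents that add atoms: none
Why: Cadiot–Chodkiewicz coupling, in which the monovalent copper acetylide of 3 couples with bromoalkyne 2 to give the unsymmetrical 1,3-diyne while hydroxylamine keeps copper monovalent and suppresses homocoupling.

**Step 3**
Reactants: 4 tetradec-13-ene-7,9-diyn-1-ol
Product: 5 (7Z,9Z)-tetradeca-7,9,13-trien-1-ol
Conditions: Zn dust activated with Cu(OAc)2 and AgNO3, MeOH/H2O (1:1), 40 °C
Reagents that add atoms: none
Why: Boland reduction, in which activated zinc adds hydrogen cis across each triple bond of the conjugated diyne only, so the (Z,Z)-diene should form without over-reduction and the isolated terminal alkene should stay untouched.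

**Step 4**
Reactants: 5 (7Z,9Z)-tetradeca-7,9,13-trien-1-ol
Product: 6 (5Z,7Z)-14-iodotetradeca-1,5,7-triene
Conditions: I2, PPh3, imidazole, CH2Cl2, 0 °C
Reagents that add atoms: iodine, II
Why: Appel-type iodination, in which the alcohol is activated as an alkoxyphosphonium ion and displaced by iodide (SN2) under buffered conditions that should leave the diene geometry intact.

**Step 5**
Reactants: 6 (5Z,7Z)-14-iodotetradeca-1,5,7-triene
Product: 7 [(7Z,9Z)-tetradeca-7,9,13-trien-1-yl]triphenylphosphonium iodide
Conditions: PPh3, MeCN, 80 °C, dark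
Reagents that add atoms: triphenylphosphine, c1ccc(cc1)P(c1ccccc1)c1ccccc1
Why: SN2 quaternisation of triphenylphosphine by the primary iodide gives the Wittig salt without touching the alkenes.

**Step 6**
Reactants: 8 (E)-1,4-dibromobut-2-ene; 9 dimethyl malonate (two molecules are incorporated, one at each allylic carbon of 8)
Product: 10 tetramethyl (E)-hex-3-ene-1,1,6,6-tetracarboxylate
Conditions: 9 (5 equiv), NaH (2.2 equiv), THF, 0 °C; then 8 added slowly, 0 °C to rt
Reagents that add atoms: dimethyl malonate (the second molecule of 9), COC(=O)CC(=O)OC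
Why: Twofold malonic ester alkylation, in which two molecules of sodio dimethyl malonate each displace one primary allylic bromide of 8 by SN2, should retain the E alkene, and the excess of malonate with slow addition of 8 keeps the monoalkylated intermediate protonated and so disfavours its closure to a vinylcyclopropane.

**Step 7**
Reactants: 10 tetramethyl (E)-hex-3-ene-1,1,6,6-tetracarboxylate
Product: 11 dimethyl (E)-oct-4-enedioate
Conditions: LiCl, H2O, DMSO, 150 °C
Reagents that add atoms: none
Why: Krapcho dealkoxycarbonylation, in which chloride demethylates one ester of each malonate unit and the carboxylate loses CO2, leaves the E alkene and the remaining esters intact.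

**Step 8**
Reactants: 11 dimethyl (E)-oct-4-enedioate
Product: 13 dimethyl (2E,6E,10E)-dodeca-2,6,10-trienedioate, via (E)-oct-4-enedial 12 (not isolated)
Conditions: iBu2AlH (2.1 equiv), CH2Cl2, −78 °C; then Ph3P=CHCO2Me (2.6 equiv), −78 °C to rt
Reagents that add atoms: methyl (triphenylphosphoranylidene)acetate, COC(=O)C=P(c1ccccc1)(c1ccccc1)c1ccccc1
Why: Partial ester reduction followed in the same flask by Wittig olefination with a stabilised ylide (two equivalents are incorporated), which traps the aldehydes as they are released from the aluminium hemiacetals and should give both new enoates with E geometry.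

**Step 9**
Reactants: 13 dimethyl (2E,6E,10E)-dodeca-2,6,10-trienedioate
Product: 14 dimethyl (2E,2'E)-5,5'-[(2S,3S)-oxirane-2,3-diyl]bis(pent-2-enoate)
Conditions: L-fructose-derived Shi ketone (enantiomer of the usual D-fructose-derived catalyst, 30 mol%), KHSO5 (as Oxone), K2CO3, Bu4NHSO4, aq. Na2B4O7 buffer, MeCN/CH2(OMe)2, 0 °C
Reagents that add atoms: potassium peroxymonosulfate, [K+].[O-]S(=O)(=O)OO
Why: Shi asymmetric epoxidation, in which the chiral dioxirane should attack only the electron-rich central trans alkene (the two enoates are deactivated) through the spiro transition state and set C6 and C7 as (S,S), the mirror image of the (R,R) sense given by the D-series ketone.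

**Step 10**
Reactants: 14 dimethyl (2E,2'E)-5,5'-[(2S,3S)-oxirane-2,3-diyl]bis(pent-2-enoate)
Product: 15 dimethyl (2E,6R,7S,10E)-6-hydroperoxy-7-hydroxydodeca-2,10-dienedioate
Conditions: anhydrous H2O2 in Et2O (10 equiv), H3PMo12O40 (3 mol%), rt
Reagents that add atoms: hydrogen peroxide, OO
Why: Acid-catalysed epoxide perhydrolysis by SN2-type anti opening, where the twofold rotational symmetry of 14 makes the two epoxide carbons equivalent so that attack of H2O2 at either one with inversion should give the single erythro product with C6 (R, O–O) and C7 (S, OH).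

**Step 11**
Reactants: 15 dimethyl (2E,6R,7S,10E)-6-hydroperoxy-7-hydroxydodeca-2,10-dienedioate
Product: 16 methyl 2-[(3R,6R)-6-[(1S,4E)-1-hydroxy-6-methoxy-6-oxohex-4-en-1-yl]-1,2-dioxan-3-yl]acetate
Conditions: Et3N (0.3 equiv), CF3CH2OH, rt
Reagents that add atoms: none
Why: Intramolecular peroxy-Michael (6-exo-trig) addition, in which only the hydroperoxide is nucleophilic enough under amine catalysis (the C7 hydroxyl is inert and the distal enoate would need a seven-membered closure) and the reversible addition should set C3 as (R) by placing the acetate arm and the C6 side chain both equatorial on the dioxane chair (3,6-trans).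

**Step 12**
Reactants: 16 methyl 2-[(3R,6R)-6-[(1S,4E)-1-hydroxy-6-methoxy-6-oxohex-4-en-1-yl]-1,2-dioxan-3-yl]acetate
Product: 17 methyl 2-[(3R,6R)-6-[(1S,4E)-6-methoxy-6-oxo-1-(triethylsilyloxy)hex-4-en-1-yl]-1,2-dioxan-3-yl]acetate
Conditions: Et3SiCl, imidazole, CH2Cl2, 0 °C
Reagents that add atoms: chlorotriethylsilane, CC[Si](Cl)(CC)CC
Why: Silyl ether formation masks the C7 hydroxyl so that the aldehyde unveiled next stays open-chain (no lactol) and the alcohol is shielded from the ylide.

**Step 13**
Reactants: 17 methyl 2-[(3R,6R)-6-[(1S,4E)-6-methoxy-6-oxo-1-(triethylsilyloxy)hex-4-en-1-yl]-1,2-dioxan-3-yl]acetate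
Product: 19 methyl 2-[(3R,6R)-6-[(1S)-4-oxo-1-(triethylsilyloxy)butyl]-1,2-dioxan-3-yl]acetate, via secondary ozonide 18 (not isolated)
Conditions: O3, CH2Cl2, −78 °C; then Me2S, −78 °C to rt
Reagents that add atoms: ozone, [O-][O+]=O
Why: Ozonolysis with reductive work-up cleaves the only remaining C=C bond to the C10 aldehyde, the enoate terminus that enforced symmetry leaving as methyl glyoxylate, while the dialkyl peroxide and the silyl ether are inert to ozone and Me2S at low temperature.

**Step 14**
Reactants: 19 methyl 2-[(3R,6R)-6-[(1S)-4-oxo-1-(triethylsilyloxy)butyl]-1,2-dioxan-3-yl]acetate; 7 [(7Z,9Z)-tetradeca-7,9,13-trien-1-yl]triphenylphosphonium iodide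
Product: 21 methyl 2-[(3R,6R)-6-[(1S,4Z,11Z,13Z)-1-(triethylsilyloxy)octadeca-4,11,13,17-tetraen-1-yl]-1,2-dioxan-3-yl]acetate, via phosphonium ylide 20 (not isolated)
Conditions: 7 (1.3 equiv), NaN(SiMe3)2 (1.25 equiv), THF, −78 to 0 °C; then 19, −78 to −20 °C
Reagents that add atoms: none
Why: Wittig olefination with a non-stabilised ylide under lithium-free conditions at low temperature should give the C10=C11 Z alkene, the base being fully consumed in ylide formation before the peroxide-bearing aldehyde is added.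

**Step 15**
Reactants: 21 methyl 2-[(3R,6R)-6-[(1S,4Z,11Z,13Z)-1-(triethylsilyloxy)octadeca-4,11,13,17-tetraen-1-yl]-1,2-dioxan-3-yl]acetate
Product: 22 methyl 2-[(3R,6R)-6-[(1S,4Z,11Z,13Z)-1-hydroxyoctadeca-4,11,13,17-tetraen-1-yl]-1,2-dioxan-3-yl]acetate
Conditions: HF·pyridine, pyridine, THF, 0 °C
Reagents that add atoms: none
Why: Fluoride-mediated desilylation under pyridine-buffered conditions frees the C7 hydroxyl without touching the peroxide, the ester or the diene.

**Step 16**
Reactants: 22 methyl 2-[(3R,6R)-6-[(1S,4Z,11Z,13Z)-1-hydroxyoctadeca-4,11,13,17-tetraen-1-yl]-1,2-dioxan-3-yl]acetate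
Product: 23 methyl 2-[(3R,6R)-6-[(2S,5R)-5-[(7Z,9Z)-tetradeca-7,9,13-trien-1-yl]oxolan-2-yl]-1,2-dioxan-3-yl]acetate
Conditions: Co(CF3COCHCOCH3)2 (10 mol%), O2 (1 atm), cyclohexa-1,4-diene (20 equiv), toluene, 60 °C
Reagents that add atoms: none
Why: The divalent cobalt bis(β-diketonate) is oxidised by O2 to a trivalent cobalt species that binds the C7 alkoxide, the bound alkene is attacked by oxygen at C10 to leave a carbon radical at C11, and this radical is quenched by hydrogen-atom transfer from cyclohexa-1,4-diene, so the net change is a formal hydroalkoxylation. The closest known reaction type is the Mukaiyama aerobic oxidative cyclisation of pent-4-en-1-ols in its reductive-termination variant, known for 1-substituted bishomoallylic alcohols. The only ring closed is the oxolane (O–C7–C8–C9–C10), by 5-exo-trig attack of the C7 oxygen on C10; the 6-endo mode at C11 is disfavoured. The new stereocentre C10 is controlled by C7: in the chair-like transition state the bulky dioxanyl group sits pseudo-equatorial, which should give the 2,5-trans ring, i.e. (10R) from (7S), whatever the alkene geometry. The step needs selection of one of four C=C units and of hydrogen over oxygen capture at C11; the first is secured because only C10=C11 lies within reach of the cobalt-bound C7 oxygen (the diene and the vinyl group carry no directing hydroxyl), the second by the large excess of hydrogen donor. The secondary dialkyl peroxide should survive, since cobalt diketonate/oxygen systems of this kind are the ones used to prepare dialkyl peroxides.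

**Step 17**
Reactants: 23 methyl 2-[(3R,6R)-6-[(2S,5R)-5-[(7Z,9Z)-tetradeca-7,9,13-trien-1-yl]oxolan-2-yl]-1,2-dioxan-3-yl]acetate
Product: 24 2-[(3R,6R)-6-[(2S,5R)-5-[(7Z,9Z)-tetradeca-7,9,13-trien-1-yl]oxolan-2-yl]-1,2-dioxan-3-yl]acetic acid
Conditions: LiOH (3 equiv), THF/H2O (3:1), 0 °C; then aq. HCl to pH 3–4
Reagents that add atoms: lithium hydroxide, [Li+].[OH-]
Why: Ester saponification, in which hydroxide attacks the unhindered methyl ester at 0 °C faster than it can enolise the β-peroxy ester, so the dioxane and all four stereocentres should be retained.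

**Compound list**
1 | oct-7-yn-1-ol | C#CCCCCCCO | starting material
2 | 8-bromooct-7-yn-1-ol | BrC#CCCCCCCO | intermediate
3 | hex-1-en-5-yne | C=CCCC#C | starting material
4 | tetradec-13-ene-7,9-diyn-1-ol | C=CCCC#CC#CCCCCCCO | intermediate
5 | (7Z,9Z)-tetradeca-7,9,13-trien-1-ol | C=CCC/C=C\C=C/CCCCCCO | intermediate
6 | (5Z,7Z)-14-iodotetradeca-1,5,7-triene | C=CCC/C=C\C=C/CCCCCCI | intermediate
7 | [(7Z,9Z)-tetradeca-7,9,13-trien-1-yl]triphenylphosphonium iodide | C=CCC/C=C\C=C/CCCCCC[P+](c1ccccc1)(c1ccccc1)c1ccccc1.[I-] | intermediate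
8 | (E)-1,4-dibromobut-2-ene | BrC/C=C/CBr | starting material
9 | dimethyl malonate | COC(=O)CC(=O)OC | starting material
10 | tetramethyl (E)-hex-3-ene-1,1,6,6-tetracarboxylate | COC(=O)C(C/C=C/CC(C(=O)OC)C(=O)OC)C(=O)OC | intermediate
11 | dimethyl (E)-oct-4-enedioate | COC(=O)CC/C=C/CCC(=O)OC | intermediate
12 | (E)-oct-4-enedial | O=CCC/C=C/CCC=O | intermediate (not isolated)
13 | dimethyl (2E,6E,10E)-dodeca-2,6,10-trienedioate | COC(=O)/C=C/CC/C=C/CC/C=C/C(=O)OC | intermediate
14 | dimethyl (2E,2'E)-5,5'-[(2S,3S)-oxirane-2,3-diyl]bis(pent-2-enoate) | COC(=O)/C=C/CC[C@@H]1O[C@H]1CC/C=C/C(=O)OC | intermediate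
15 | dimethyl (2E,6R,7S,10E)-6-hydroperoxy-7-hydroxydodeca-2,10-dienedioate | COC(=O)/C=C/CC[C@@H](OO)[C@@H](O)CC/C=C/C(=O)OC | intermediate
16 | methyl 2-[(3R,6R)-6-[(1S,4E)-1-hydroxy-6-methoxy-6-oxohex-4-en-1-yl]-1,2-dioxan-3-yl]acetate | COC(=O)C[C@H]1CC[C@@H](OO1)[C@@H](O)CC/C=C/C(=O)OC | intermediate
17 | methyl 2-[(3R,6R)-6-[(1S,4E)-6-methoxy-6-oxo-1-(triethylsilyloxy)hex-4-en-1-yl]-1,2-dioxan-3-yl]acetate | COC(=O)C[C@H]1CC[C@@H](OO1)[C@@H](O[Si](CC)(CC)CC)CC/C=C/C(=O)OC | intermediate
18 | methyl 5-[(3S)-3-[(3R,6R)-6-(2-methoxy-2-oxoethyl)-1,2-dioxan-3-yl]-3-(triethylsilyloxy)propyl]-1,2,4-trioxolane-3-carboxylate (secondary ozonide, ring diastereomers) | COC(=O)C[C@H]1CC[C@@H](OO1)[C@@H](O[Si](CC)(CC)CC)CCC1OOC(O1)C(=O)OC | intermediate (not isolated)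
19 | methyl 2-[(3R,6R)-6-[(1S)-4-oxo-1-(triethylsilyloxy)butyl]-1,2-dioxan-3-yl]acetate | COC(=O)C[C@H]1CC[C@@H](OO1)[C@@H](O[Si](CC)(CC)CC)CCC=O | intermediate
20 | [(7Z,9Z)-tetradeca-7,9,13-trien-1-ylidene]triphenylphosphorane | C=CCC/C=C\C=C/CCCCCC=P(c1ccccc1)(c1ccccc1)c1ccccc1 | intermediate (not isolated)
21 | methyl 2-[(3R,6R)-6-[(1S,4Z,11Z,13Z)-1-(triethylsilyloxy)octadeca-4,11,13,17-tetraen-1-yl]-1,2-dioxan-3-yl]acetate | COC(=O)C[C@H]1CC[C@@H](OO1)[C@@H](O[Si](CC)(CC)CC)CC/C=C\CCCCC/C=C\C=C/CCC=C | intermediate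
22 | methyl 2-[(3R,6R)-6-[(1S,4Z,11Z,13Z)-1-hydroxyoctadeca-4,11,13,17-tetraen-1-yl]-1,2-dioxan-3-yl]acetate | COC(=O)C[C@H]1CC[C@@H](OO1)[C@@H](O)CC/C=C\CCCCC/C=C\C=C/CCC=C | intermediate
23 | methyl 2-[(3R,6R)-6-[(2S,5R)-5-[(7Z,9Z)-tetradeca-7,9,13-trien-1-yl]oxolan-2-yl]-1,2-dioxan-3-yl]acetate | C=CCC/C=C\C=C/CCCCCC[C@@H]1CC[C@@H]([C@H]2CC[C@H](CC(=O)OC)OO2)O1 | intermediate
24 | 2-[(3R,6R)-6-[(2S,5R)-5-[(7Z,9Z)-tetradeca-7,9,13-trien-1-yl]oxolan-2-yl]-1,2-dioxan-3-yl]acetic acid | C=CCC/C=C\C=C/CCCCCC[C@@H]1CC[C@@H]([C@H]2CC[C@H](CC(=O)O)OO2)O1 | target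

**Step count and risks**
Total step count: 17. Longest linear sequence: 12 steps (steps 6 to 17, from (E)-1,4-dibromobut-2-ene); the side-chain branch (steps 1 to 5) joins at step 14.

Steps most likely to fail:

1. Step 16. The C11 radical may be captured by oxygen instead of hydrogen (oxygenation at C11), peroxyl radicals may add to the (Z,Z)-diene and isomerise it, and cobalt may induce O–O cleavage of the dioxane. The fallback sets out from alkenol 22 and comes back at ester 23 by an oxygen-free electrophilic closure. 22 would be cyclised with Hg(OCOCF3)2 in CH2Cl2 at −20 °C (intramolecular oxymercuration) and exchanged with aqueous NaCl to give methyl 2-[(3R,6R)-6-[(2S,5S)-5-[(7Z,9Z)-1-(chloromercurio)tetradeca-7,9,13-trien-1-yl]oxolan-2-yl]-1,2-dioxan-3-yl]acetate F1 (both C11 epimers). F1 would be demercurated with NaBH4 in aqueous NaOH/THF at −20 °C under argon to give 23. Dialkyl peroxides are expected to tolerate divalent mercury salts and borohydride demercuration; the 2,5-trans preference should be weaker than in the cobalt reaction, so the trans isomer would be separated by chromatography.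

2. Step 14. The basic ylide may attack the O–O bond, trigger base-induced fragmentation at the peroxide α-hydrogens or open the dioxane by enolisation and β-elimination of the peroxy ester. The fallback sets out from alcohol 5 and aldehyde 19 and comes back at ester 23 by a Julia–Kocienski olefination. Mitsunobu reaction of 5 with 1-phenyl-1H-tetrazole-5-thiol (PPh3, DIAD, THF) would give 5-[(7Z,9Z)-tetradeca-7,9,13-trien-1-ylsulfanyl]-1-phenyl-1H-tetrazole F2. Oxidation with H2O2 and (NH4)6Mo7O24 in EtOH would give 5-[(7Z,9Z)-tetradeca-7,9,13-trien-1-ylsulfonyl]-1-phenyl-1H-tetrazole F3. KN(SiMe3)2 added to a mixture of F3 and 19 in DME at −60 °C, so that the sulfonyl carbanion is trapped as it forms, would give methyl 2-[(3R,6R)-6-[(1S,4E,11Z,13Z)-1-(triethylsilyloxy)octadeca-4,11,13,17-tetraen-1-yl]-1,2-dioxan-3-yl]acetate F4. HF·pyridine would give methyl 2-[(3R,6R)-6-[(1S,4E,11Z,13Z)-1-hydroxyoctadeca-4,11,13,17-tetraen-1-yl]-1,2-dioxan-3-yl]acetate F5. F5 would be cyclised under the conditions of step 16 to 23, since the C10=C11 geometry is erased at the C11 radical.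

3. Step 11. Ring closure may show poor facial selectivity at C3 if it does not equilibrate, and the secondary hydroperoxide may undergo base-induced dehydration. The fallback sets out from hydroperoxide 15 and comes back at 16. The closure would be run to full conversion without relying on kinetic selection, and the C3 epimer, methyl 2-[(3S,6R)-6-[(1S,4E)-1-hydroxy-6-methoxy-6-oxohex-4-en-1-yl]-1,2-dioxan-3-yl]acetate F6, would be separated from 16 by chromatography. F6 would then be epimerised in a separate thermodynamic relay: catalytic DBU in MeCN at 0 °C should reopen the ring by E1cB elimination to the anion of hydroperoxide 15 and allow re-closure to the diequatorial isomer 16, with recycling of residual F6.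

**Further compounds**
F1 | step 16 | methyl 2-[(3R,6R)-6-[(2S,5S)-5-[(7Z,9Z)-1-(chloromercurio)tetradeca-7,9,13-trien-1-yl]oxolan-2-yl]-1,2-dioxan-3-yl]acetate | COC(=O)C[C@H]1CC[C@@H](OO1)[C@@H]1CC[C@H](O1)C([Hg]Cl)CCCCC/C=C\C=C/CCC=C
F2 | step 14 | 5-[(7Z,9Z)-tetradeca-7,9,13-trien-1-ylsulfanyl]-1-phenyl-1H-tetrazole | C=CCC/C=C\C=C/CCCCCCSc1nnnn1-c1ccccc1
F3 | step 14 | 5-[(7Z,9Z)-tetradeca-7,9,13-trien-1-ylsulfonyl]-1-phenyl-1H-tetrazole | C=CCC/C=C\C=C/CCCCCCS(=O)(=O)c1nnnn1-c1ccccc1
F4 | step 14 | methyl 2-[(3R,6R)-6-[(1S,4E,11Z,13Z)-1-(triethylsilyloxy)octadeca-4,11,13,17-tetraen-1-yl]-1,2-dioxan-3-yl]acetate | COC(=O)C[C@H]1CC[C@@H](OO1)[C@@H](O[Si](CC)(CC)CC)CC/C=C/CCCCC/C=C\C=C/CCC=C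
F5 | step 14 | methyl 2-[(3R,6R)-6-[(1S,4E,11Z,13Z)-1-hydroxyoctadeca-4,11,13,17-tetraen-1-yl]-1,2-dioxan-3-yl]acetate | COC(=O)C[C@H]1CC[C@@H](OO1)[C@@H](O)CC/C=C/CCCCC/C=C\C=C/CCC=C
F6 | step 11 | methyl 2-[(3S,6R)-6-[(1S,4E)-1-hydroxy-6-methoxy-6-oxohex-4-en-1-yl]-1,2-dioxan-3-yl]acetate | COC(=O)C[C@@H]1CC[C@@H](OO1)[C@@H](O)CC/C=C/C(=O)OC
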